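## The problem

The target is apigenin that carries a 2-methoxy-5-(methoxycarbonyl)phenyl group (ring D) on C6. It consists of a chromone (rings A and C), the 4-hydroxyphenyl ring B on C2, and ring D joined to ring A through the C6–D1 bond, which lies between the 5-OH and 7-OH groups and faces the D2 methoxy group. There is no stereocentre, and the biaryl axis bears only small oxygen substituents, so the task is one of connectivity and regiochemistry. Ring D must end up on C6 and not on C8; these positions differ only in which of the three phloroglucinol oxygens becomes the ring oxygen O1, and 5,7-dihydroxyflavones can exchange them under acid by ring opening and reclosure. On ring D the methoxy group must be ortho and the ester meta to the biaryl bond. The methyl ester and the single aryl methyl ether have to survive beside three phenols that are freed at the end. This rules out hydroxide, hydride, hard carbon nucleophiles once the ester is present, and unselective ether cleavage; the chromone enone is electrophilic and reducible and is best made late. The C6–D1 bond is the crowded one: a cross-coupling would have to join an electron-rich carbon flanked by two oxygens to an ortho-substituted partner. Ring D itself offers a way round. Its donor (OMe on D2) and acceptor (CO2Me on D5) are para, the pattern left by a 2-methoxybutadiene and a propiolate after [4+2] addition and loss of two hydrogens, and D1 with D6 correspond to the carbonyl and methyl carbons of the acetyl group of 2,4,6-trihydroxyacetophenone, whose ring can serve as ring A.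

## Retrosynthesis

**Target 17 to flavone 16.** The three phenols are unveiled last by cutting three O–benzyl bonds. Benzyl is preferred to methyl, silyl or acetal protection because it withstands organometallic addition, heating, DDQ and palladium catalysis. It leaves by hydrogenolysis, which touches neither the methyl ether nor the methyl ester. Compound 16 differs from 17 only in protection, but it removes every acidic proton from the steps before it. The forward reaction must spare the C2=C3 bond of the chromone.

**Flavone 16 to iodophenol 13 and alkyne 14.** Ring C is cut at O1–C2, C3–C4 and C4–C4a, which returns an o-iodophenol, the terminal arylalkyne 14 and one carbonyl carbon from carbon monoxide. Compared with the chalcone and diketone routes to ring C, this cut needs no enolisable acetyl ketone and no strong base beside the methyl ester. It also fixes the 6-aryl regiochemistry by construction: the only free hydroxyl of 13 lies para to ring D and must become O1. Compound 13 has lost rings B and C. The forward reaction must insert carbon monoxide at a di-ortho-substituted aryl–palladium bond and then close in the 6-endo sense.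

**Iodophenol 13 to phenol 12 and allyl ether 11.** The C–I bond and then the O–allyl bond are cut. In 12 the two open positions of ring A are equivalent and each is ortho to the free hydroxyl, so iodination has no regiochemical choice to make. It need only stop after one iodine. The allyl group of 11 is what keeps the para oxygen distinct from its two benzylated neighbours; zerovalent palladium removes it without disturbing them.

**Biaryl 11 to cyclohexadiene 10, and 10 to diene 8 and methyl propiolate 9.** Ring D is first taken back to its dihydro form by adding hydrogens at D3 and D6, and then cut at D3–D4 and D5–D6. The neighbouring cut, the C6–D1 biaryl bond, would demand a coupling at a carbon flanked by two benzyloxy groups. The ring cut avoids this, because C6–D1 is already present as the bond between ring A and the former acetyl carbon. The precursors are an achiral diene and a four-carbon ester. The forward cycloaddition must place the methoxy group para to the ester and must tolerate an aryl group that crowds the D6 terminus. The dehydrogenation of 10 needs only a quinone.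

**Diene 8 to carbinol 7, ketone 3 and methyl vinyl ether 4.** The D1=D6 double bond is taken back to a tertiary alcohol and the D1–D2 bond is cut. This gives an aryl methyl ketone and a 1-methoxyvinyl anion, used as the lithium reagent 5 and its cerium derivative 6. The only methyl ether of the target thus arrives as an enol ether with no methylation step. Dehydration of 7 can run only toward the methyl group, since the vinyl side has no β-hydrogen. The forward addition must beat enolisation of a hindered ketone, and the dehydration must spare the enol ether.

**Ketone 3 to 2 and 2,4,6-trihydroxyacetophenone 1.** The two O–benzyl bonds and then the O–allyl bond are cut. The order follows the intrinsic reactivity of 1: the 4-hydroxyl is the most acidic and the least hindered and is allylated first, and the two chelated ortho hydroxyls are benzylated afterwards under forcing conditions. The reverse pattern, with the distinct group on an ortho oxygen, is easier to make but would lead to the 8-aryl flavone. The selectivity of the first alkylation is therefore the price of the correct regiochemistry.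

## Roads not taken

**Alternative 1:** The C6–D1 bond would be cut and made intramolecularly. Ring D would be hung from O5 as a di-tert-butylsilylene diether, giving the iodide A2. Zerovalent palladium generated from Pd(OAc)2 and tricyclohexylphosphine would insert into the D1–I bond; carbonate and pivalate would assist cleavage of C6–H; reductive elimination would close a temporary seven-membered dioxasilepine and give A1. Removal of the bridge, methylation of the D2 hydroxyl and debenzylation would follow.
- Merits: the flavone core is used intact, the tether can reach C6 but not C8, and after unbridging the chelated 5-OH is so poor a nucleophile that selective methylation on ring D is plausible. The route would be about three steps shorter than the chosen one, and in step count it is the better plan.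
- Weak points: the mixed diaryloxysilane must be assembled on the chelated, hindered 5-OH. Si–OAr bonds are labile to carbonate and pivalate at the temperatures such C–H cleavage needs. C6–H is flanked by two oxygen substituents. Biaryl formation through a seven-membered silicon-tethered palladacycle has no close analogy.
- Comparison: the chosen plan is longer, but it never forms the crowded biaryl bond with a metal, and each of its steps belongs to an established reaction type. In Alternative 1 everything depends on one unprecedented ring closure.

**Alternative 2:** Ring A would be cut at C4a–C5 and stored as the 3-aryl-4-hydroxy-2-pyranone A4, a masked linear polyketide. Mg(OMe)2 in methanol would open the lactone to a magnesium-chelated triketo ester, whose C4a carbanion would attack the ester carbonyl C5 in a Claisen closure to give the trihydroxychalcone A3.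
- Merits: the plan is biomimetic, ring D is attached to an sp3 carbon before ring A exists so that no hindered coupling arises, and ring A needs no protecting groups. It probably reaches the chalcone stage in fewer steps than the chosen plan reaches 13.
- Weak points: the triketo ester can also fold by aldol condensation. The cinnamoyl enone of A4 is a Michael acceptor for methoxide and for the internal enolates. Most seriously, A3 has two free hydroxyls ortho to the carbonyl, and oxidative cyclisation can close through either. Closure through the hydroxyl next to ring D gives the 8-aryl flavone A5, and acid can interconvert the 6- and 8-aryl series.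
- Comparison: the chosen plan pays for its extra steps with a differentiated para oxygen, which makes the 6-aryl outcome certain, and with intermediates that are not prone to refolding.

**Alternative 3:** Ring A would be grown on a pyranone by benzannulation. Irradiation of the pyranonyl diazoketone A7 would trigger a Wolff shift (forming C8a–C8) to a vinylketene. [2+2] addition of the siloxyalkyne A8 would form C5–C6 and C7–C8. Four-electron opening of the cyclobutenone and six-electron closure (C4a–C5) would give A6, with 5-OH free and O7 silylated.
- Merits: this is the most convergent plan. The polarity of the ynol ether places ring D between the hydroxyl and the silyloxy group, the O5/O7 differentiation comes free, and only two deprotections remain. If it worked it would be shorter than the chosen route.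
- Weak points: aryl siloxyalkynes are normally made by ynolate homologation of an ester, and ring D already carries a methyl ester that must stay. The 4-pyranone chromophore is itself photoactive and competes with the Wolff step. The vinyl partner of the ketene is the electron-poor double bond of a vinylogous ester, a substrate class on which this benzannulation has not been shown.
- Comparison: the chosen plan sets against the better convergence of Alternative 3 that its intermediates are ordinary benzenoid compounds or a diene used at once, and that no step is asked to work on a new substrate class.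

Key step: step 5

Assumption: the C6–D1 axis is treated as configurationally labile, as the stereo-free structure implies, and 1-(benzyloxy)-4-ethynylbenzene (14) is taken to be purchasable.

## Route

Step 1
Reactants: 1 2,4,6-trihydroxyacetophenone
Product: 2 1-[4-(allyloxy)-2,6-dihydroxyphenyl]ethan-1-one
Conditions: allyl bromide (1.0 equiv), K2CO3 (1.0 equiv), acetone, 0 °C to rt
Reagents that add atoms: allyl bromide, C=CCBr
Why: Williamson etherification; the 4-hydroxyl is the most acidic and the only one that neither chelates nor flanks the acetyl group, so one equivalent of base and halide should alkylate it first.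

Step 2
Reactants: 2 1-[4-(allyloxy)-2,6-dihydroxyphenyl]ethan-1-one
Product: 3 1-[4-(allyloxy)-2,6-bis(benzyloxy)phenyl]ethan-1-one
Conditions: BnBr (2.5 equiv), K2CO3, Bu4NI (cat.), DMF, 70 °C
Reagents that add atoms: benzyl bromide, BrCc1ccccc1
Why: Williamson etherification under forcing conditions; the chelated ortho phenols need DMF, heat and iodide catalysis, all far below the temperature at which the aryl allyl ether would undergo Claisen rearrangement.

Step 3
Reactants: 3 1-[4-(allyloxy)-2,6-bis(benzyloxy)phenyl]ethan-1-one; 4 methyl vinyl ether
Product: 7 2-[4-(allyloxy)-2,6-bis(benzyloxy)phenyl]-3-methoxybut-3-en-2-ol (racemic), via 1-methoxyvinyllithium 5 (not isolated), via dichloro(1-methoxyvinyl)cerium 6 (not isolated)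
Conditions: 4, t-BuLi, THF, −78 to 0 °C; CeCl3 (anhydrous), −78 °C; then 3, −78 °C; aq NH4Cl
Reagents that add atoms: none
Why: 1,2-addition of a 1-alkoxyvinyl organometallic (acyl anion equivalent) to a ketone; transmetalation to the less basic organocerium reagent should suppress enolisation of the hindered aryl methyl ketone. The carbinol stereocentre forms racemic and is destroyed in step 4.

Step 4
Reactants: 7 2-[4-(allyloxy)-2,6-bis(benzyloxy)phenyl]-3-methoxybut-3-en-2-ol
Product: 8 2-[4-(allyloxy)-2,6-bis(benzyloxy)phenyl]-3-methoxybuta-1,3-diene
Conditions: Burgess reagent, PhMe, 50 °C; filtration through Et3N-deactivated silica, used at once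
Reagents that add atoms: none
Why: Burgess dehydration, a syn elimination from the sulfamate ester of a tertiary benzylic alcohol; only the methyl group offers β-hydrogens, so the 1,1-disubstituted alkene is the only possible olefin, and the neutral conditions spare the acid-labile enol ether.

Step 5
Reactants: 8 2-[4-(allyloxy)-2,6-bis(benzyloxy)phenyl]-3-methoxybuta-1,3-diene; 9 methyl propiolate
Product: 10 methyl 5-[4-(allyloxy)-2,6-bis(benzyloxy)phenyl]-4-methoxycyclohexa-1,4-diene-1-carboxylate
Conditions: 9 (5 equiv), BHT (cat.), PhMe, 110 °C, sealed base-washed tube
Reagents that add atoms: none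
Why: Thermal Diels–Alder reaction of normal electron demand, concerted but asynchronous: the 2-methoxy group raises the diene HOMO and puts its largest terminal coefficient on D3, which bonds first to the electrophilic β-carbon (D4) of the propiolate, and D6 then closes onto the ester-bearing carbon D5. The closest known reaction type is the cycloaddition of 2-alkoxy- and 2-silyloxybuta-1,3-dienes with propiolate esters, which gives 1-alkoxy-4-carboalkoxycyclohexa-1,4-dienes. Ring D is closed in one suprafacial [4+2] event that forms D3–D4 and D5–D6 and leaves the D1=D2 enol ether and the D4=D5 enoate unconjugated. No stereocentre is created, and 10 is achiral because ring A is symmetric about its bond to D1. The selectivity needed is regiochemical, OMe para to CO2Me; it should be secured because the methoxy group is the only conjugating donor on the diene, the di-ortho-substituted aryl ring on D1 being forced roughly perpendicular to the diene and so exerting little orbital bias. The 2,3-disubstitution raises the population of the reactive s-cis conformer, and the linear alkyne is the slimmest possible partner for the D6 terminus, which the ortho benzyloxy groups flank. The allyl ether is neither a competent dienophile nor prone to Claisen rearrangement at this temperature, and BHT with acid-free glassware guards against polymerisation and enol ether hydrolysis.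

Step 6
Reactants: 10 methyl 5-[4-(allyloxy)-2,6-bis(benzyloxy)phenyl]-4-methoxycyclohexa-1,4-diene-1-carboxylate
Product: 11 methyl 3-[4-(allyloxy)-2,6-bis(benzyloxy)phenyl]-4-methoxybenzoate
Conditions: DDQ (1.1 equiv), PhMe, rt
Reagents that add atoms: none
Why: Quinone dehydrogenation: DDQ abstracts hydride from a doubly allylic CH2 (D3 or D6) and proton loss gives the arene, driven by aromatisation; benzyl and allyl aryl ethers are inert to DDQ at room temperature.

Step 7
Reactants: 11 methyl 3-[4-(allyloxy)-2,6-bis(benzyloxy)phenyl]-4-methoxybenzoate
Product: 12 methyl 3-[2,6-bis(benzyloxy)-4-hydroxyphenyl]-4-methoxybenzoate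
Conditions: Pd(PPh3)4 (5 mol %), morpholine, THF, rt
Reagents that add atoms: none
Why: Tsuji–Trost deallylation: zerovalent palladium ionises the aryl allyl ether to a π-allyl complex that morpholine captures; benzyl ethers, the methyl ether and the ester are not touched.

Step 8
Reactants: 12 methyl 3-[2,6-bis(benzyloxy)-4-hydroxyphenyl]-4-methoxybenzoate
Product: 13 methyl 3-[2,6-bis(benzyloxy)-4-hydroxy-3-iodophenyl]-4-methoxybenzoate
Conditions: NIS (1.0 equiv), CH2Cl2, −20 to 0 °C
Reagents that add atoms: N-iodosuccinimide, O=C1CCC(=O)N1I
Why: Electrophilic aromatic iodination; the two open positions of ring A are equivalent, each ortho to the hydroxyl and ortho or para to a benzyloxy group, while ring D is deactivated by its ester. One equivalent at low temperature should hold the reaction at the mono-iodide.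

Step 9
Reactants: 13 methyl 3-[2,6-bis(benzyloxy)-4-hydroxy-3-iodophenyl]-4-methoxybenzoate; 14 1-(benzyloxy)-4-ethynylbenzene
Product: 16 methyl 3-[5,7-bis(benzyloxy)-2-(4-benzyloxyphenyl)-4-oxo-4H-chromen-6-yl]-4-methoxybenzoate, via o-hydroxyaryl ynone 15 (not isolated)
Conditions: CO (20 bar), PdCl2(dppf) (5 mol %), Et2NH, 120 °C
Reagents that add atoms: carbon monoxide, [C-]#[O+]
Why: Palladium-catalysed carbonylative Sonogashira coupling and annulation of an o-iodophenol with a terminal alkyne: oxidative addition, CO insertion and alkynylation give ynone 15, and in the secondary amine the phenol closes by 6-endo oxa-Michael addition to the flavone and not 5-exo to an aurone. Only the hydroxyl para to ring D is free, so the 6-aryl isomer is the only possible one.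

Step 10
Reactants: 16 methyl 3-[5,7-bis(benzyloxy)-2-(4-benzyloxyphenyl)-4-oxo-4H-chromen-6-yl]-4-methoxybenzoate
Product: 17 methyl 3-[5,7-dihydroxy-2-(4-hydroxyphenyl)-4-oxo-4H-chromen-6-yl]-4-methoxybenzoate
Conditions: H2 (1 atm), 10% Pd/C, EtOAc/MeOH, rt
Reagents that add atoms: none
Why: Hydrogenolysis of benzyl aryl ethers over Pd/C; the methyl ether and methyl ester are inert, and the chromone C2=C3 bond should persist at 1 atm if the reaction is stopped after uptake of three equivalents.

## Compound list

1 | 2,4,6-trihydroxyacetophenone | CC(=O)c1c(O)cc(O)cc1O | starting material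
2 | 1-[4-(allyloxy)-2,6-dihydroxyphenyl]ethan-1-one | CC(=O)c1c(O)cc(OCC=C)cc1O | intermediate
3 | 1-[4-(allyloxy)-2,6-bis(benzyloxy)phenyl]ethan-1-one | CC(=O)c1c(OCc2ccccc2)cc(OCC=C)cc1OCc1ccccc1 | intermediate
4 | methyl vinyl ether | C=COC | starting material
5 | 1-methoxyvinyllithium (not isolated) | [Li]C(=C)OC | intermediate
6 | dichloro(1-methoxyvinyl)cerium (not isolated) | C=C(OC)[Ce](Cl)Cl | intermediate
7 | 2-[4-(allyloxy)-2,6-bis(benzyloxy)phenyl]-3-methoxybut-3-en-2-ol (racemic) | C=C(OC)C(C)(O)c1c(OCc2ccccc2)cc(OCC=C)cc1OCc1ccccc1 | intermediate
8 | 2-[4-(allyloxy)-2,6-bis(benzyloxy)phenyl]-3-methoxybuta-1,3-diene | C=C(OC)C(=C)c1c(OCc2ccccc2)cc(OCC=C)cc1OCc1ccccc1 | intermediate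
9 | methyl propiolate | C#CC(=O)OC | starting material
10 | methyl 5-[4-(allyloxy)-2,6-bis(benzyloxy)phenyl]-4-methoxycyclohexa-1,4-diene-1-carboxylate (achiral) | COC(=O)C1=CCC(OC)=C(c2c(OCc3ccccc3)cc(OCC=C)cc2OCc2ccccc2)C1 | intermediate
11 | methyl 3-[4-(allyloxy)-2,6-bis(benzyloxy)phenyl]-4-methoxybenzoate | COC(=O)c1ccc(OC)c(-c2c(OCc3ccccc3)cc(OCC=C)cc2OCc2ccccc2)c1 | intermediate
12 | methyl 3-[2,6-bis(benzyloxy)-4-hydroxyphenyl]-4-methoxybenzoate | COC(=O)c1ccc(OC)c(-c2c(OCc3ccccc3)cc(O)cc2OCc2ccccc2)c1 | intermediate
13 | methyl 3-[2,6-bis(benzyloxy)-4-hydroxy-3-iodophenyl]-4-methoxybenzoate | COC(=O)c1ccc(OC)c(-c2c(OCc3ccccc3)cc(O)c(I)c2OCc2ccccc2)c1 | intermediate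
14 | 1-(benzyloxy)-4-ethynylbenzene | C#Cc1ccc(OCc2ccccc2)cc1 | starting material
15 | methyl 3-[2,6-bis(benzyloxy)-3-[3-(4-benzyloxyphenyl)prop-2-ynoyl]-4-hydroxyphenyl]-4-methoxybenzoate (not isolated) | COC(=O)c1ccc(OC)c(-c2c(OCc3ccccc3)cc(O)c(C(=O)C#Cc3ccc(OCc4ccccc4)cc3)c2OCc2ccccc2)c1 | intermediate
16 | methyl 3-[5,7-bis(benzyloxy)-2-(4-benzyloxyphenyl)-4-oxo-4H-chromen-6-yl]-4-methoxybenzoate | COC(=O)c1ccc(OC)c(-c2c(OCc3ccccc3)cc3oc(-c4ccc(OCc5ccccc5)cc4)cc(=O)c3c2OCc2ccccc2)c1 | intermediate
17 | methyl 3-[5,7-dihydroxy-2-(4-hydroxyphenyl)-4-oxo-4H-chromen-6-yl]-4-methoxybenzoate (no stereocentre) | COC(=O)c1ccc(OC)c(-c2c(O)cc3oc(-c4ccc(O)cc4)cc(=O)c3c2O)c1 | target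

## Step count and risks

Total step count: 10. Longest linear sequence: 10 steps (1 to 17); compounds 4, 9 and 14 are bought.

**Step 5 (key step).** The cycloaddition may be too slow. The two benzyloxy groups of the perpendicular aryl ring sit above and below the diene next to the D6 terminus, so oligomerisation of the diene, polymerisation of the propiolate or hydrolysis of the enol ether by traces of acid could overtake ring closure. A weaker orbital bias than expected would also erode the regiochemistry. The fallback builds the biaryl bond in place of ring D and sets out from ketone 3. Baeyer–Villiger oxidation (mCPBA, NaHCO3, CH2Cl2; the electron-rich aryl group migrates) would give 4-(allyloxy)-2,6-bis(benzyloxy)phenyl acetate F1. Methanolysis (K2CO3, MeOH) would give 4-(allyloxy)-2,6-bis(benzyloxy)phenol F2, and Tf2O with pyridine would give 4-(allyloxy)-2,6-bis(benzyloxy)phenyl trifluoromethanesulfonate F3. Suzuki–Miyaura coupling of F3 with commercial [2-methoxy-5-(methoxycarbonyl)phenyl]boronic acid (Pd(OAc)2, SPhos, K3PO4, PhMe/H2O, 90 °C) rejoins the route at 11. The price is a coupling with three ortho substituents, which the ring construction was designed to avoid, and some allyl ether loss at the palladium stage is possible.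

**Step 3.** Proton transfer from the acetyl group to the organometallic (enolisation) may outrun carbonyl addition at this twisted, di-ortho-substituted ketone even with cerium, and the carbinol must then still be dehydrated without loss of the enol ether. The fallback makes use of the enolisation and sets out from 3. KHMDS and PhNTf2 (THF, −78 °C) would give 1-[4-(allyloxy)-2,6-bis(benzyloxy)phenyl]vinyl trifluoromethanesulfonate F4. The coupling partner tributyl(1-methoxyvinyl)stannane F5 would be made from 5 and Bu3SnCl. Stille coupling of F4 with F5 (Pd(PPh3)4, CuCl, LiCl, DMSO, rt to 45 °C) gives diene 8 directly, bypassing 7 and step 4. The allyl ether has no soft nucleophile to be transferred to in this coupling, but it is the group to watch.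

**Step 1.** Site selectivity may be lost through a second allylation at an ortho oxygen or C-allylation of the phloroglucinol phenoxide. The fallback is Mitsunobu etherification of 1 with allyl alcohol (PPh3, DIAD, THF, 0 °C). Here the unhindered, most acidic 4-hydroxyl is the one that protonates the betaine and is alkylated, and no free phenoxide is present for C-alkylation. It returns to the route at 2 and makes no new compound (F0).

**Step 9.** Carbon monoxide insertion may fail to keep pace with direct alkynylation at the hindered, electron-rich aryl–palladium centre, or the ynone may close in the 5-exo sense. The fallback is a classical ring C construction from 13. Stille coupling with commercial tributyl(1-ethoxyvinyl)stannane (PdCl2(PPh3)2, dioxane, 90 °C) would give methyl 3-[2,6-bis(benzyloxy)-3-(1-ethoxyvinyl)-4-hydroxyphenyl]-4-methoxybenzoate F6. Dilute HCl on work-up would hydrolyse it to methyl 3-[3-acetyl-2,6-bis(benzyloxy)-4-hydroxyphenyl]-4-methoxybenzoate F7. LiHMDS (3 equiv) and 4-(benzyloxy)benzoyl chloride (THF, −78 °C to rt; Baker–Venkataraman-type acylation) would give methyl 3-[2,6-bis(benzyloxy)-3-[3-(4-benzyloxyphenyl)-3-oxopropanoyl]-4-hydroxyphenyl]-4-methoxybenzoate F8. Cyclodehydration (TsOH, PhMe, 80 °C) returns to the route at 16. The base is non-nucleophilic, so the methyl ester should survive.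

**Step 10.** The C2=C3 double bond of the chromone may be over-reduced, or cleavage may stall at the 5- and 7-benzyl ethers that flank ring D. The fallback is Lewis-acid debenzylation of 16 with BCl3 and pentamethylbenzene as cation scavenger (CH2Cl2, −78 °C). The aryl methyl ether is not peri to a carbonyl and, like the methyl ester, should survive. It returns to the route at 17 and makes no new compound (F0).

## Further compounds

F1 | step 5 | 4-(allyloxy)-2,6-bis(benzyloxy)phenyl acetate | CC(=O)Oc1c(OCc2ccccc2)cc(OCC=C)cc1OCc1ccccc1
F2 | step 5 | 4-(allyloxy)-2,6-bis(benzyloxy)phenol | Oc1c(OCc2ccccc2)cc(OCC=C)cc1OCc1ccccc1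
F3 | step 5 | 4-(allyloxy)-2,6-bis(benzyloxy)phenyl trifluoromethanesulfonate | O=S(=O)(Oc1c(OCc2ccccc2)cc(OCC=C)cc1OCc1ccccc1)C(F)(F)F
F4 | step 3 | 1-[4-(allyloxy)-2,6-bis(benzyloxy)phenyl]vinyl trifluoromethanesulfonate | C=C(OS(=O)(=O)C(F)(F)F)c1c(OCc2ccccc2)cc(OCC=C)cc1OCc1ccccc1
F5 | step 3 | tributyl(1-methoxyvinyl)stannane | CCCC[Sn](CCCC)(CCCC)C(=C)OC
F0 | step 1 | none | none
F6 | step 9 | methyl 3-[2,6-bis(benzyloxy)-3-(1-ethoxyvinyl)-4-hydroxyphenyl]-4-methoxybenzoate | COC(=O)c1ccc(OC)c(-c2c(OCc3ccccc3)cc(O)c(C(=C)OCC)c2OCc2ccccc2)c1
F7 | step 9 | methyl 3-[3-acetyl-2,6-bis(benzyloxy)-4-hydroxyphenyl]-4-methoxybenzoate | COC(=O)c1ccc(OC)c(-c2c(OCc3ccccc3)cc(O)c(C(C)=O)c2OCc2ccccc2)c1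
F8 | step 9 | methyl 3-[2,6-bis(benzyloxy)-3-[3-(4-benzyloxyphenyl)-3-oxopropanoyl]-4-hydroxyphenyl]-4-methoxybenzoate | COC(=O)c1ccc(OC)c(-c2c(OCc3ccccc3)cc(O)c(C(=O)CC(=O)c3ccc(OCc4ccccc4)cc3)c2OCc2ccccc2)c1
F0 | step 10 | none | none
A1 | alternative 1 | silylene-bridged 6-arylflavone (product of the direct arylation) | COC(=O)c1ccc2c(c1)-c1c(OCc3ccccc3)cc3oc(-c4ccc(OCc5ccccc5)cc4)cc(=O)c3c1O[Si](C(C)(C)C)(C(C)(C)C)O2
A2 | alternative 1 | methyl 4-[[7-(benzyloxy)-2-(4-benzyloxyphenyl)-4-oxo-4H-chromen-5-yl]oxy-di-tert-butylsilyl]oxy-3-iodobenzoate (bridged precursor) | COC(=O)c1ccc(O[Si](C(C)(C)C)(C(C)(C)C)Oc2cc(OCc3ccccc3)cc3oc(-c4ccc(OCc5ccccc5)cc4)cc(=O)c23)c(I)c1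
A3 | alternative 2 | 3'-aryl-2',4',6'-trihydroxy-4-benzyloxychalcone, (E) | COC(=O)c1ccc(OC)c(-c2c(O)cc(O)c(C(=O)/C=C/c3ccc(OCc4ccccc4)cc3)c2O)c1
A4 | alternative 2 | methyl 3-[6-[(E)-4-(4-benzyloxyphenyl)-2-oxobut-3-enyl]-4-hydroxy-2-oxo-2H-pyran-3-yl]-4-methoxybenzoate | COC(=O)c1ccc(OC)c(-c2c(O)cc(CC(=O)/C=C/c3ccc(OCc4ccccc4)cc3)oc2=O)c1
A5 | alternative 2 | methyl 3-[2-(4-benzyloxyphenyl)-5,7-dihydroxy-4-oxo-4H-chromen-8-yl]-4-methoxybenzoate (8-aryl isomer) | COC(=O)c1ccc(OC)c(-c2c(O)cc(O)c3c(=O)cc(-c4ccc(OCc5ccccc5)cc4)oc23)c1
A6 | alternative 3 | 7-O-triisopropylsilyl-4'-O-benzyl derivative of the target | COC(=O)c1ccc(OC)c(-c2c(O[Si](C(C)C)(C(C)C)C(C)C)cc3oc(-c4ccc(OCc5ccccc5)cc4)cc(=O)c3c2O)c1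
A7 | alternative 3 | 2-(diazoacetyl)-6-(4-benzyloxyphenyl)-4H-pyran-4-one | [N-]=[N+]=CC(=O)c1cc(=O)cc(-c2ccc(OCc3ccccc3)cc2)o1
A8 | alternative 3 | methyl 4-methoxy-3-[(triisopropylsilyloxy)ethynyl]benzoate | COC(=O)c1ccc(OC)c(C#CO[Si](C(C)C)(C(C)C)C(C)C)c1
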